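## The problem

Atom labels follow the order of the atoms in the target SMILES (hydrogens omitted): C1–C7 heptyl, C8=C9, C10, O11, C12, C13(=O14), O15, C16, C17, C18(O19), C20, C21, C22, C23=C24(C25), C26, C27(O28).

The target is a 2-oxabicyclo[2.2.2]octan-3-one cage (bridgeheads C12 and C16; bridges C13–O15, C22–C21 and C27–C26). A cyclopentane is fused across C16–C21 and a 3,6-dihydro-2H-pyran across C12–C22 through the bridgehead oxygen O11. Of the seven stereocentres, C12, C22 and C21 are contiguous on the carbocycle and carry C13, C23 and C20 on one face; C16 is then dictated by the lactone bridge. Three centres are not dictated by the cage: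

- C18, a remote carbinol with O19 trans to C22;
- C27, whose hydroxyl points away from the lactone bridge;
- C10, whose alkenyl group is pseudo-axial and syn to C13.

C27 can be set by hydride attack on a ketone from the open lactone face, and C10 by kinetic axial attack on an oxocarbenium ion held in one half-chair by the cage. C18 is best taken from the chiral pool, because the less hindered face of a C18 ketone on the cage leads to the wrong epimer; it then has to help in setting C21. The doubly allylic ether at C10, the tertiary-alkyl α-alkoxy lactone with its β-hydroxyl, and three alkenes forbid cationic, strongly basic or hydrogenative steps late in the route. The cage should therefore be closed before C10 and C8=C9 are in place. The enabling feature is the carbocycle C12–C22–C21–C16–C26–C27: it maps onto a cis dienophile C12=C22 held in a butenolide and a 1-oxygenated diene C27=C26–C16=C21 whose C16=C21 bond is a cyclopentene. The cycloaddition leaves the alkene C16=C26 exactly where the lactone bridge has to be attached.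

## Retrosynthesis

**C27 and the protecting groups (31 ⇐ 30 ⇐ 29 ⇐ 28 ⇐ 27 ⇐ 26).** The last operations correct C27 and remove silicon. A cycloaddition with an (E)-enol ether unavoidably gives the C27 epimer, so the carbinol is oxidised to ketone 29 and reduced from the lactone face to 30. Both silyl ethers of 26 are removed first (27). The unhindered O19 is then re-silylated selectively (28), which is more reliable than a selective cleavage at the hindered C27 ether. The epimeric, bulky C27 silyl ether is kept until this point on purpose (see the reduction of 20).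

**C9–C10 (26 ⇐ 22 + 25).** The side chain is cut at the doubly allylic ether carbon. An alkenyl nucleophile 25, made from non-1-yne 23, adds to the oxocarbenium ion from lactol acetate 22. The opposite polarity (hydride onto a C10-alkenyl cation) would place the alkenyl group equatorial, which is the wrong epimer. The forward step must be 1,2-regioselective and must attack syn to C13.

**C10 oxidation level (22 ⇐ 20).** The acetate comes from the unsaturated lactone of bis-lactone 20 by reductive acetylation. This asks for discrimination between two lactones. The cage lactone is a tertiary-alkyl ester of a quaternary acid, flanked on one face by the pyranone ring and C20 and on the other by the epimeric C27 silyl ether.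

**O15–C16 (20 ⇐ 19 ⇐ 18).** The lactone bridge is cut back to carboxylic acid 18 and the alkene C16=C26. Iodolactonisation followed by radical deiodination is preferred to protic hydro-acyloxylation, because the C27 oxygen is allylic in 18 and would ionise under strong acid. In 18 O11 is already acylated (it cannot form a 7-oxanorbornane) and C23 is sp2 (no competing ether formation), so only the carboxylate can capture C16.

**C23=C24 and O11–C10 (18 ⇐ 17 ⇐ 16 ⇐ 15).** The pyranone is cut at the alkene and at the ester C–O bond. A (Z)-selective olefination of the C23 aldehyde installs C24, C25 and C10; loss of the O11 benzoate lets O11 close the lactone. The aldehyde is stored in the cycloadduct 15 as a menthyl acetal of the butyrolactone. Hydrolysis gives hydroxy lactone 16, and ring opening by base frees C13 as a carboxylate and C23 as an aldehyde at once. This avoids the transposition of a simple butyrolactone, which would leave a free C23 hydroxyl next to the C16 cation site.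

**Key disconnection (15 ⇐ 10 + 14).** C21–C22 and C12–C27 are cut in a [4+2] sense. Diene 10 carries the C18 stereocentre; dienophile 14 is a 3-benzoyloxybutenolide with a (5R)-menthyloxy group on C23. This group raises C23 to the aldehyde level and adds a second facial control element that is matched with the weak, remote control by C18. A triisopropylsilyl enol ether is chosen for O28 because it survives the acetal hydrolysis and later shields the cage lactone. The precursors are two small rings; the product holds four of the seven stereocentres.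

**Diene (10 ⇐ 9 ⇐ 8 ⇐ 6 + 7; 6 ⇐ 5 ⇐ 4 ⇐ 3 ⇐ 2 ⇐ 1).** C16–C26 is cut between alkenyl triflate 6 and the ethoxyvinylboronate 7. The triflate fixes the ring alkene at C16=C21, away from the silyloxy carbon, and comes from ketone 5. The ketone is reached from monoacetate 1 by silylation, deacetylation, oxidation and hydrogenation. With this order the (1S,4R) antipode 1 gives (R)-configured C18.

**Dienophile (14 ⇐ 13 ⇐ 12 ⇐ 11).** The enol benzoate is cut back to diol 12 by bis-benzoylation and β-elimination of the C4 benzoate. The diol is the dihydroxylation product of the known menthyloxybutenolide 11.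

## Roads not taken

**Alternative 1: Pauson–Khand closure.** The cut removes C16–C21, C17–C18 and C18–C20 together. In the forward step Co2(CO)8 (zerovalent cobalt) complexes an ethynyl group on C22 and, with an amine N-oxide, joins it to an exocyclic enol-lactone alkene C16=C17 and CO. This closes the cyclopentenone and the carbocycle and gives A1.

- Merits: three C–C bonds and two rings in one step on a substrate that already carries the pyran, the side chain and the correct C27. Neither a late C10 alkenylation nor a C27 inversion would be needed, and in these respects A1 is better than the chosen plan.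
- Weak points: a 1,1-disubstituted O-acyl enol alkene that must become a quaternary, oxygen-bearing C16 is a poor alkene partner, and the enol lactone is labile. C8=C9 and C23=C24 can compete for the metal. After A1, C21 and C18 must be set by reduction of the enone and the ketone in the presence of two other alkenes; the open face of the C18 ketone leads to O19 syn to C22, the wrong epimer.
- Against the convergence of A1 the chosen plan sets C18 from the chiral pool, C21 from a stereospecific cycloaddition, and a cage that is built before any sensitive alkene is present.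

**Alternative 2: Prins, ring expansion, lactonisation cascade.** The cut removes C12–C22 and O15–C16 and returns C20 from C21 to C16 (a cyclobutane). In the forward step Sc(OTf)3 or Me2AlCl activates a C12 ketone of an α-keto tert-butyl ester. The (Z)-alkene carbon C22 attacks it, C20 migrates, and the ester captures the C16 cation, giving A2.

- Merits: the whole cage with five stereocentres, a free O11 hydroxyl and the correct C27 in one step. It is shorter than steps 11–15 of the chosen route and needs no C27 inversion.
- Weak points: everything depends on one flexible C27 stereocentre controlling the face of the carbonyl addition and the choice between two cyclobutane bonds (this choice sets C18 and C21). Cyclobutylcarbinyl cations also eliminate, shift hydride or open. The Lewis acid meets two silyl ethers and a benzylic ether. After A2 the hindered tertiary O11 hydroxyl still has to be acylated to build the pyranone.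
- The chosen plan is longer to the cage, but its stereochemistry rests on a suprafacial cycloaddition with matched reagent and substrate control, and O11 is acylated from the start.

**Alternative 3: Ireland–Claisen ring contraction.** The cut is C12–C22 by a [3,3] shift. The silyl ketene acetal (LDA, Me3SiCl) of a six-membered lactone whose ester oxygen sits on C24 rearranges through a boat, breaks O–C24 and gives the dihydropyran acid A3.

- Merits: C10 is taken from a carbinol and transferred, and C12 and C22 arise by chirality transfer. This is better than the facial attack on an oxocarbenium ion that the chosen plan needs at step 18.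
- Weak points: A3 still lacks C26–C27 and O15–C16. The cage would have to be closed by a carbonyl-ene or Prins step and a lactonisation at tertiary C16, on a molecule that already holds the doubly allylic ether and three alkenes and with no control of C27. The enolate carries a β-alkoxy group, and boat versus chair selectivity is open.
- Against the secure C10 of A3 the chosen plan sets the stereoelectronic argument for axial attack plus an alkynyl fallback, and a cage completed before acid-sensitive groups appear.

Key step: step 11

Remark: compounds 7, 11 and both antipodes of cis-4-acetoxycyclopent-2-en-1-ol are taken as purchasable; with the order silylation, deacetylation, oxidation, only the (1S,4R) antipode 1 leads to (R)-configured C18.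

## Steps

Step 1
Reactants: 1 (1S,4R)-cis-4-acetoxycyclopent-2-en-1-ol
Product: 2 (1R,4S)-4-[(tert-butyldiphenylsilyl)oxy]cyclopent-2-en-1-yl acetate
Conditions: tBuPh2SiCl, imidazole, DMF, rt
Reagents that add atoms: tert-butyl(chloro)diphenylsilane, CC(C)(C)[Si](Cl)(c1ccccc1)c1ccccc1
Why: Silylation of the free allylic alcohol; this carbon becomes C18 and the robust ether stays until step 19.

Step 2
Reactants: 2 (1R,4S)-4-[(tert-butyldiphenylsilyl)oxy]cyclopent-2-en-1-yl acetate
Product: 3 (1R,4S)-4-[(tert-butyldiphenylsilyl)oxy]cyclopent-2-en-1-ol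
Conditions: K2CO3 (cat.), MeOH, 0 °C to rt
Reagents that add atoms: none
Why: Mild methanolysis (transesterification) of the acetate; the silyl ether is not affected.

Step 3
Reactants: 3 (1R,4S)-4-[(tert-butyldiphenylsilyl)oxy]cyclopent-2-en-1-ol
Product: 4 (S)-4-[(tert-butyldiphenylsilyl)oxy]cyclopent-2-en-1-one
Conditions: MnO2, CH2Cl2, rt
Reagents that add atoms: none
Why: Allylic alcohol oxidation to the enone; the silyloxy stereocentre is untouched.

Step 4
Reactants: 4 (S)-4-[(tert-butyldiphenylsilyl)oxy]cyclopent-2-en-1-one
Product: 5 (R)-3-[(tert-butyldiphenylsilyl)oxy]cyclopentan-1-one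
Conditions: H2 (1 atm), Pd/C, EtOAc, rt
Reagents that add atoms: none
Why: Heterogeneous hydrogenation of the enone alkene in a neutral medium, which avoids β-elimination of the silyloxy group.

Step 5
Reactants: 5 (R)-3-[(tert-butyldiphenylsilyl)oxy]cyclopentan-1-one
Product: 6 (R)-4-[(tert-butyldiphenylsilyl)oxy]cyclopent-1-en-1-yl trifluoromethanesulfonate
Conditions: KN(SiMe3)2, THF, −78 °C; PhNTf2, −78 °C to 0 °C
Reagents that add atoms: N-phenylbis(trifluoromethanesulfonimide), O=S(=O)(N(c1ccccc1)S(=O)(=O)C(F)(F)F)C(F)(F)F
Why: Kinetic enolisation should occur at the α-carbon remote from the bulky silyloxy carbon; O-triflation then fixes the alkene as C16=C21.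

Step 6
Reactants: 6 (R)-4-[(tert-butyldiphenylsilyl)oxy]cyclopent-1-en-1-yl trifluoromethanesulfonate; 7 (E)-2-(2-ethoxyvinyl)-4,4,5,5-tetramethyl-1,3,2-dioxaborolane
Product: 8 tert-butyl({(1R)-3-[(E)-2-ethoxyvinyl]cyclopent-3-en-1-yl}oxy)diphenylsilane
Conditions: Pd(PPh3)4 (zerovalent palladium, cat.), K3PO4, dioxane–H2O, 60 °C
Reagents that add atoms: none
Why: Suzuki–Miyaura coupling of an alkenyl triflate with an alkenylboronate; it forms C16–C26 without moving the ring alkene.

Step 7
Reactants: 8 tert-butyl({(1R)-3-[(E)-2-ethoxyvinyl]cyclopent-3-en-1-yl}oxy)diphenylsilane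
Product: 9 2-{(4R)-4-[(tert-butyldiphenylsilyl)oxy]cyclopent-1-en-1-yl}acetaldehyde
Conditions: 1 M HCl, THF, 0 °C, short contact; crude product used at once
Reagents that add atoms: water, O
Why: Kinetic enol ether hydrolysis: protonation at C26 and loss of ethanol give the β,γ-unsaturated aldehyde; cold, brief exposure should prevent conjugation into the ring.

Step 8
Reactants: 9 2-{(4R)-4-[(tert-butyldiphenylsilyl)oxy]cyclopent-1-en-1-yl}acetaldehyde
Product: 10 tert-butyl[((1R)-3-{(E)-2-[(triisopropylsilyl)oxy]vinyl}cyclopent-3-en-1-yl)oxy]diphenylsilane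
Conditions: iPr3SiOTf, Et3N, CH2Cl2, −78 °C to 0 °C
Reagents that add atoms: triisopropylsilyl trifluoromethanesulfonate, CC(C)[Si](OS(=O)(=O)C(F)(F)F)(C(C)C)C(C)C
Why: Soft enolisation removes the doubly activated C26 proton and gives the conjugated silyl dienol ether, expected mainly as the (E) isomer because the bulky silyloxy group avoids the ring; the ring alkene stays at C16=C21.

Step 9
Reactants: 11 (5R)-5-{[(1R,2S,5R)-2-isopropyl-5-methylcyclohexyl]oxy}furan-2(5H)-one
Product: 12 (3S,4R,5R)-3,4-dihydroxy-5-(l-menthyloxy)dihydrofuran-2(3H)-one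
Conditions: OsO4 (cat.), N-methylmorpholine N-oxide, acetone–H2O, rt
Reagents that add atoms: N-methylmorpholine N-oxide, C[N+]1([O-])CCOCC1; water, O
Why: Catalytic cis-dihydroxylation of the butenolide, anti to the menthyloxy group; the two new centres are removed again in step 10, so their configuration is not critical.

Step 10
Reactants: 12 (3S,4R,5R)-3,4-dihydroxy-5-(l-menthyloxy)dihydrofuran-2(3H)-one
Product: 14 (5R)-5-(l-menthyloxy)-2-oxo-2,5-dihydrofuran-3-yl benzoate, via dibenzoate 13 (not isolated)
Conditions: BzCl, pyridine, 4-(dimethylamino)pyridine (cat.), CH2Cl2, 0 °C to rt; then Et3N, rt, short time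
Reagents that add atoms: benzoyl chloride, O=C(Cl)c1ccccc1
Why: Bis-benzoylation followed by E1cB β-elimination: the acidic C3–H is removed and the anti C4 benzoate leaves, as is known for 2,3-di-O-benzoyl aldono-1,4-lactones. A mild amine and short contact should leave the acetal carbon C5 (later C23) untouched.

Step 11
Reactants: 10 tert-butyl[((1R)-3-{(E)-2-[(triisopropylsilyl)oxy]vinyl}cyclopent-3-en-1-yl)oxy]diphenylsilane; 14 (5R)-5-(l-menthyloxy)-2-oxo-2,5-dihydrofuran-3-yl benzoate
Product: 15 endo Diels–Alder adduct (menthyloxy butyrolactone cis-fused at C12–C22 to the cyclohexene C12–C22–C21–C16(=C26)–C27; O11 benzoate; iPr3SiO on C27 cis to C13; tBuPh2SiO on C18)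
Conditions: toluene, 110 °C, sealed tube, 2,6-di-tert-butyl-4-methylphenol (cat.); diene in excess
Reagents that add atoms: none
Why: Thermal, concerted but asynchronous normal-demand [4+2] cycloaddition (diene HOMO, butenolide LUMO); the closest known class is the cycloaddition of 1-silyloxydienes to α-substituted 5-alkoxybutenolides that creates a quaternary α-carbon. The six-membered carbocycle closes suprafacially on both partners: the nucleophilic terminus C21 leads at the β-carbon C22 and the oxygenated terminus C27 follows at C12, the ortho orientation being set by the silyloxy group. C12 and C22 are set by the dienophile, which should be attacked only anti to the C23 menthyloxy group, while the ring alkene keeps C13 and C23 cis. C21 is set by attack on the diene face anti to the C18 silyl ether, and with (5R)-14 this is the same pairing that the dienophile demands (matched double stereodifferentiation). C27 follows from the (E)-enol ether and the endo position of the lactone, which place O28 cis to C13 and C20; this is the C27 epimer of the target, inverted in steps 21–22 and used until then as a shield for the cage lactone. The step needs ortho regiochemistry, endo orientation and facial control; these are secured by the 1-silyloxy group, the cis-fused lactone lying under the diene, and the menthyloxy group reinforced by C18. Any (Z)-enol ether is far less reactive and should be left behind.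

Step 12
Reactants: 15 endo Diels–Alder adduct
Product: 16 hydroxy lactone (C23 lactol, epimer mixture; pseudo-acid of the C23 aldehyde and the C13 acid)
Conditions: CF3CO2H–H2O–THF, rt to 40 °C
Reagents that add atoms: water, O
Why: Acid hydrolysis of the acylal-type menthyl acetal; only the cis-fused hydroxy lactone can close, so C22 keeps its configuration. The iPr3Si and tBuPh2Si ethers and the benzoate should tolerate aqueous CF3CO2H.

Step 13
Reactants: 16 hydroxy lactone
Product: 18 pyranone carboxylic acid, via (Z)-enoate 17 (not isolated)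
Conditions: 16 + KN(SiMe3)2 (1 equiv), THF, −78 °C, added to (CF3CH2O)2P(O)CH(CH3)CO2Et, KN(SiMe3)2, 18-crown-6, THF, −78 °C; then NaOMe, MeOH, 0 °C to rt; aq. HCl work-up
Reagents that add atoms: ethyl 2-[bis(2,2,2-trifluoroethoxy)phosphoryl]propanoate, CCOC(=O)C(C)P(=O)(OCC(F)(F)F)OCC(F)(F)F
Why: Still–Gennari olefination of the ring-opened aldehyde carboxylate should give the (Z)-trisubstituted enoate under kinetic control. Methoxide then removes the benzoate and the freed O11 closes the unsaturated six-membered lactone, which is possible only for the (Z) isomer. O11 stays acylated while C23 is an aldehyde, so retro-aldol opening is excluded.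

Step 14
Reactants: 18 pyranone carboxylic acid
Product: 19 iodo cage lactone (O15–C16 closed, iodine on C26 anti to O15)
Conditions: I2, NaHCO3, MeCN–H2O, 0 °C to rt, dark
Reagents that add atoms: iodine, II
Why: Iodolactonisation: the axial C13 carboxylate opens the iodonium ion at the more substituted carbon C16 (Markovnikov, anti addition) and closes the 2-oxabicyclo[2.2.2]octanone, so C16 can form only with the configuration dictated by C12. The neutral medium avoids ionisation of the allylic C27 silyl ether, and neither O11 (acylated) nor C23 (sp2) can compete.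

Step 15
Reactants: 19 iodo cage lactone
Product: 20 cage bis-lactone (pyranone plus 2-oxabicyclo[2.2.2]octanone; 27-epi iPr3Si ether)
Conditions: Bu3SnH (excess, concentrated), azobis(isobutyronitrile) (cat.), toluene, 80 °C
Reagents that add atoms: none
Why: Radical chain deiodination of the secondary iodide; a high stannane concentration should outrun 1,2-acyloxy migration of the β-acyloxyalkyl radical.

Step 16
Reactants: 20 cage bis-lactone
Product: 22 lactol acetate (C10 acetoxy acetal), via aluminium lactolate 21 (not isolated)
Conditions: iBu2AlH (1.2 equiv), CH2Cl2, −78 °C; then pyridine, 4-(dimethylamino)pyridine, Ac2O, −78 °C to 0 °C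
Reagents that add atoms: acetic anhydride, CC(=O)OC(C)=O
Why: Reductive acetylation: the hydride should add once to the more accessible unsaturated lactone, and the aluminium lactolate is acetylated in the same flask. The cage lactone is a tertiary-alkyl ester of a quaternary acid, screened by the pyranone ring and C20 on one face and by the C27 iPr3SiO group on the other.

Step 17
Reactants: 23 non-1-yne
Product: 25 potassium (E)-trifluoro(non-1-en-1-yl)borate, via alkenylboronate 24 (not isolated)
Conditions: catecholborane, neat, 70 °C; then KHF2, H2O–MeOH, rt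
Reagents that add atoms: catecholborane, B1Oc2ccccc2O1; potassium hydrogen difluoride, F.[F-].[K+]
Why: syn-Hydroboration of the terminal alkyne gives the (E)-alkenylboronate, which KHF2 converts into the stable trifluoroborate.

Step 18
Reactants: 22 lactol acetate; 25 potassium (E)-trifluoro(non-1-en-1-yl)borate
Product: 26 bis-silyl ether of the C27 epimer of the target
Conditions: BF3·OEt2, MeCN–CH2Cl2, −40 °C to 0 °C
Reagents that add atoms: none
Why: BF3·OEt2 ionises the allylic acetate to a conjugated oxocarbenium ion, and the alkenyltrifluoroborate adds at C10 with retention of the (E) alkene. The cage holds the cation in one half-chair with C13 pseudo-axial on C12; axial attack, which leads directly to the half-chair product, is syn to C13 and gives the target configuration at C10.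

Step 19
Reactants: 26 bis-silyl ether of the C27 epimer of the target
Product: 27 C27 epimer of the target (diol)
Conditions: Bu4NF, AcOH (1:1), THF, rt to 45 °C
Reagents that add atoms: none
Why: Fluoride cleaves both silyl ethers; buffering with AcOH keeps the medium non-basic, so the β-hydroxy lactone cannot undergo retro-aldol opening.

Step 20
Reactants: 27 C27 epimer of the target (diol)
Product: 28 19-O-triethylsilyl ether of the C27 epimer
Conditions: Et3SiCl (1.1 equiv), imidazole, CH2Cl2, −40 °C
Reagents that add atoms: chlorotriethylsilane, CC[Si](Cl)(CC)CC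
Why: The unhindered cyclopentanol O19 is silylated selectively; the C27 hydroxyl, flanked by quaternary C12 and the lactone bridge, should not react at low temperature.

Step 21
Reactants: 28 19-O-triethylsilyl ether of the C27 epimer
Product: 29 C27 ketone
Conditions: Dess–Martin periodinane, NaHCO3, CH2Cl2, rt
Reagents that add atoms: none
Why: Dess–Martin oxidation of the hindered secondary alcohol under buffered conditions; the β-keto lactone cannot enolise toward quaternary C12.

Step 22
Reactants: 29 C27 ketone
Product: 30 19-O-triethylsilyl ether of the target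
Conditions: NaBH4, MeOH–CH2Cl2, −40 °C
Reagents that add atoms: none
Why: The ketone is reduced much faster than the lactone. Hydride should enter from the face of the flat lactone bridge, away from the inward hydrogens on C21 and C22, so O28 ends anti to the lactone as in the target.

Step 23
Reactants: 30 19-O-triethylsilyl ether of the target
Product: 31 CNP0127096.1
Conditions: HF·pyridine, pyridine, THF, 0 °C
Reagents that add atoms: none
Why: Buffered HF removes the triethylsilyl ether without ionising the doubly allylic ether at C10.

## Compound list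

1 | (1S,4R)-cis-4-acetoxycyclopent-2-en-1-ol | CC(=O)O[C@@H]1C[C@H](O)C=C1 | starting material
2 | (1R,4S)-4-[(tert-butyldiphenylsilyl)oxy]cyclopent-2-en-1-yl acetate | CC(=O)O[C@@H]1C[C@H](O[Si](c2ccccc2)(c2ccccc2)C(C)(C)C)C=C1 | intermediate
3 | (1R,4S)-4-[(tert-butyldiphenylsilyl)oxy]cyclopent-2-en-1-ol | O[C@@H]1C[C@H](O[Si](c2ccccc2)(c2ccccc2)C(C)(C)C)C=C1 | intermediate
4 | (S)-4-[(tert-butyldiphenylsilyl)oxy]cyclopent-2-en-1-one | O=C1C[C@H](O[Si](c2ccccc2)(c2ccccc2)C(C)(C)C)C=C1 | intermediate
5 | (R)-3-[(tert-butyldiphenylsilyl)oxy]cyclopentan-1-one | O=C1C[C@H](O[Si](c2ccccc2)(c2ccccc2)C(C)(C)C)CC1 | intermediate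
6 | (R)-4-[(tert-butyldiphenylsilyl)oxy]cyclopent-1-en-1-yl trifluoromethanesulfonate | O=S(=O)(OC1=CC[C@@H](O[Si](c2ccccc2)(c2ccccc2)C(C)(C)C)C1)C(F)(F)F | intermediate
7 | (E)-2-(2-ethoxyvinyl)-4,4,5,5-tetramethyl-1,3,2-dioxaborolane | CCO/C=C/B1OC(C)(C)C(C)(C)O1 | starting material
8 | tert-butyl({(1R)-3-[(E)-2-ethoxyvinyl]cyclopent-3-en-1-yl}oxy)diphenylsilane | CCO/C=C/C1=CC[C@@H](O[Si](c2ccccc2)(c2ccccc2)C(C)(C)C)C1 | intermediate
9 | 2-{(4R)-4-[(tert-butyldiphenylsilyl)oxy]cyclopent-1-en-1-yl}acetaldehyde | O=CCC1=CC[C@@H](O[Si](c2ccccc2)(c2ccccc2)C(C)(C)C)C1 | intermediate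
10 | tert-butyl[((1R)-3-{(E)-2-[(triisopropylsilyl)oxy]vinyl}cyclopent-3-en-1-yl)oxy]diphenylsilane (diene) | CC(C)[Si](C(C)C)(C(C)C)O/C=C/C1=CC[C@@H](O[Si](c2ccccc2)(c2ccccc2)C(C)(C)C)C1 | intermediate
11 | (5R)-5-{[(1R,2S,5R)-2-isopropyl-5-methylcyclohexyl]oxy}furan-2(5H)-one | O=C1O[C@@H](O[C@@H]2C[C@H](C)CC[C@H]2C(C)C)C=C1 | starting material
12 | (3S,4R,5R)-3,4-dihydroxy-5-(l-menthyloxy)dihydrofuran-2(3H)-one (cis-diol, both hydroxyls trans to the menthyloxy group) | O=C1O[C@@H](O[C@@H]2C[C@H](C)CC[C@H]2C(C)C)[C@H](O)[C@@H]1O | intermediate
13 | (3S,4R,5R)-5-(l-menthyloxy)-2-oxotetrahydrofuran-3,4-diyl dibenzoate | O=C1O[C@@H](O[C@@H]2C[C@H](C)CC[C@H]2C(C)C)[C@H](OC(=O)c2ccccc2)[C@@H]1OC(=O)c1ccccc1 | intermediate (not isolated)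
14 | (5R)-5-(l-menthyloxy)-2-oxo-2,5-dihydrofuran-3-yl benzoate (dienophile) | O=C1O[C@@H](O[C@@H]2C[C@H](C)CC[C@H]2C(C)C)C=C1OC(=O)c1ccccc1 | intermediate
15 | endo adduct: γ-lactone C13(=O)–O–C23H(O-l-menthyl) cis-fused at C12–C22 to cyclohexene C12–C22–C21–C16(=C26)–C27; benzoate on O11; iPr3SiO on C27 cis to C13, C23 and C20; tBuPh2SiO on C18 trans to C22; menthyloxy trans to C21 | O=C1O[C@@H](O[C@@H]3C[C@H](C)CC[C@H]3C(C)C)[C@H]2[C@]1(OC(=O)c3ccccc3)[C@@H](O[Si](C(C)C)(C(C)C)C(C)C)C=C3C[C@H](O[Si](c4ccccc4)(c4ccccc4)C(C)(C)C)C[C@@H]23 | intermediate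
16 | hydroxy lactone: as 15 with OH in place of menthyloxy on C23 (lactol epimers) | O=C1OC(O)[C@H]2[C@]1(OC(=O)c3ccccc3)[C@@H](O[Si](C(C)C)(C(C)C)C(C)C)C=C3C[C@H](O[Si](c4ccccc4)(c4ccccc4)C(C)(C)C)C[C@@H]23 | intermediate
17 | (Z)-enoate: C22 bears (Z)-CH=C(CH3)CO2Et, C12 bears the benzoate and the C13 carboxylic acid (present as potassium carboxylate) | CCOC(=O)/C(C)=C\[C@H]1[C@@](OC(=O)c2ccccc2)(C(=O)O)[C@@H](O[Si](C(C)C)(C(C)C)C(C)C)C=C2C[C@H](O[Si](c3ccccc3)(c3ccccc3)C(C)(C)C)C[C@@H]12 | intermediate (not isolated)
18 | pyranone carboxylic acid: 3-methyl-5,6-dihydro-2H-pyran-2-one (C10=O, C23=C24) trans-fused at C12–C22 to the cyclohexene; free C13 acid on C12 | CC1=C[C@H]2[C@@](OC1=O)(C(=O)O)[C@@H](O[Si](C(C)C)(C(C)C)C(C)C)C=C1C[C@H](O[Si](c3ccccc3)(c3ccccc3)C(C)(C)C)C[C@@H]21 | intermediate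
19 | iodo cage lactone: 2-oxabicyclo[2.2.2]octan-3-one closed at O15–C16, iodine on C26 anti to O15 | O=C1O[C@@]23C(=O)O[C@]4(C[C@H](O[Si](c5ccccc5)(c5ccccc5)C(C)(C)C)C[C@H]4[C@H]2C=C1C)[C@@H](I)[C@@H]3O[Si](C(C)C)(C(C)C)C(C)C | intermediate
20 | cage bis-lactone (C10 pyranone, C13 cage lactone, 27-epi iPr3Si ether, 19-O-tBuPh2Si ether) | O=C1O[C@@]23C(=O)O[C@]4(C[C@H](O[Si](c5ccccc5)(c5ccccc5)C(C)(C)C)C[C@H]4[C@H]2C=C1C)C[C@@H]3O[Si](C(C)C)(C(C)C)C(C)C | intermediate
21 | diisobutylaluminium lactolate at C10 | CC(C)C[Al](CC(C)C)OC1O[C@@]23C(=O)O[C@]4(C[C@H](O[Si](c5ccccc5)(c5ccccc5)C(C)(C)C)C[C@H]4[C@H]2C=C1C)C[C@@H]3O[Si](C(C)C)(C(C)C)C(C)C | intermediate (not isolated)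
22 | lactol acetate at C10 (anomer mixture) | CC(=O)OC1O[C@@]23C(=O)O[C@]4(C[C@H](O[Si](c5ccccc5)(c5ccccc5)C(C)(C)C)C[C@H]4[C@H]2C=C1C)C[C@@H]3O[Si](C(C)C)(C(C)C)C(C)C | intermediate
23 | non-1-yne | CCCCCCCC#C | starting material
24 | (E)-2-(non-1-en-1-yl)-1,3,2-benzodioxaborole | CCCCCCC/C=C/B1Oc2ccccc2O1 | intermediate (not isolated)
25 | potassium (E)-trifluoro(non-1-en-1-yl)borate | CCCCCCC/C=C/[B-](F)(F)F.[K+] | intermediate
26 | 19-O-tBuPh2Si, 28-O-iPr3Si ether of the C27 epimer of the target | CCCCCCC/C=C/[C@H]1O[C@@]23C(=O)O[C@]4(C[C@H](O[Si](c5ccccc5)(c5ccccc5)C(C)(C)C)C[C@H]4[C@H]2C=C1C)C[C@@H]3O[Si](C(C)C)(C(C)C)C(C)C | intermediate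
27 | C27 epimer of the target (diol) | CCCCCCC/C=C/[C@H]1O[C@@]23C(=O)O[C@]4(C[C@H](O)C[C@H]4[C@H]2C=C1C)C[C@@H]3O | intermediate
28 | 19-O-triethylsilyl ether of the C27 epimer | CCCCCCC/C=C/[C@H]1O[C@@]23C(=O)O[C@]4(C[C@H](O[Si](CC)(CC)CC)C[C@H]4[C@H]2C=C1C)C[C@@H]3O | intermediate
29 | C27 ketone, 19-O-triethylsilyl ether | CCCCCCC/C=C/[C@H]1O[C@@]23C(=O)O[C@]4(C[C@H](O[Si](CC)(CC)CC)C[C@H]4[C@H]2C=C1C)CC3=O | intermediate
30 | 19-O-triethylsilyl ether of the target | CCCCCCC/C=C/[C@H]1O[C@@]23C(=O)O[C@]4(C[C@H](O[Si](CC)(CC)CC)C[C@H]4[C@H]2C=C1C)C[C@H]3O | intermediate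
31 | CNP0127096.1 | CCCCCCC/C=C/[C@H]1O[C@@]23C(=O)O[C@]4(C[C@H](O)C[C@H]4[C@H]2C=C1C)C[C@H]3O | target

Total step count: 23. Longest linear sequence: 20 steps (steps 1–8, 11–16, 18–23).

## Least certain steps and fallbacks

**Step 11 (key step).** The likeliest failure is slow cycloaddition with erosion of endo or facial selectivity, because a quaternary, oxygen-bearing C12 is formed next to the bulky C27 silyloxy carbon. The fallback moves the C12 oxygen to a later stage. It sets out from 10 and the parent butenolide 11, which is less hindered and forms only a tertiary C12. Heating them in toluene should give the benzoate-free adduct F1 with the same endo and anti sense. Enolisation with KN(SiMe3)2 at −78 °C and oxidation with 2-(phenylsulfonyl)-3-phenyloxaziridine would give the α-hydroxy lactone F2; the oxygen enters on the convex face, which keeps the cis ring fusion. Benzoylation (BzCl, 4-(dimethylamino)pyridine, Et3N) returns to the route at 15.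

**Step 12.** Hydrolysis of the hindered menthyl acetal may be too slow, and prolonged acid would then start to cleave the allylic silyl ether. The fallback replaces Brønsted hydrolysis by Lewis-acid transthioacetalisation. It sets out from 15: propane-1,3-dithiol and BF3·OEt2 at −20 °C would open the pseudo-ester to the dithiane acid F3. Dethioacetalisation with MeI and CaCO3 in aqueous MeCN lets the aldehyde close onto the acid and returns to the route at 16.

**Step 13.** Poor conversion of the hindered, carboxylate-flanked aldehyde or erosion of (Z) selectivity is possible; base could also epimerise C22. The fallback gives up kinetic (Z) control. It sets out from 16: the neutral stabilised ylide Ph3P=C(CH3)CO2Et would give the (E)-enoate F4. NaOEt in EtOH removes the benzoate to give the (E)-hydroxy ester acid F5. Irradiation (photochemical E to Z isomerisation of the enoate) lets the (Z) isomer lactonise as it forms and returns to the route at 18.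

**Step 14.** Loss of regiocontrol (carboxylate attack at C26 to give the bicyclo[3.2.1] γ-lactone) or reversible, unproductive iodonium formation at the hindered alkene could intervene. The fallback is a radical-polar crossover hydro-acyloxylation instead of a halonium process. It sets out from 18 and uses the cobalt salen complex Co(C16H14N2O2) (divalent cobalt), N-fluoro-2,4,6-trimethylpyridinium triflate and PhSiH3. Hydrogen-atom transfer to C26 and oxidation of the tertiary C16 radical are followed by capture by the carboxylic acid. This returns to the route at 20, skips step 15 and makes no new compound (F0).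

**Step 16.** The hydride may fail to discriminate and also attack the α-alkoxy cage lactone. The fallback accepts double reduction. It sets out from 20: excess iBu2AlH followed by Ac2O, pyridine and 4-(dimethylamino)pyridine would give the bis(lactol acetate) F6. With 25 and BF3·OEt2 only the allylic C10 acetate should ionise, since the C13 acetal is not conjugated and lies next to the electron-poor C12; this gives the alkenylated cage lactol acetate F7. Methanolysis (K2CO3, MeOH) to the cage lactol F8 and oxidation with Pr4NRuO4 (cat.) and N-methylmorpholine N-oxide return to the route at 26.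

**Step 18.** Facial selectivity at C10 may be poor, because the stereoelectronically preferred axial path is syn to the pseudo-axial C13 carbonyl; attack at C23 or proton loss from the cation could also occur. The fallback uses a slimmer, linear nucleophile and adjusts the oxidation level afterwards. Potassium non-1-ynyltrifluoroborate F9 would be made from 23 (BuLi, B(OMe)3, then KHF2). With BF3·OEt2 it sets out from 22 and would give the C10 alkyne F10. trans-Hydrosilylation with (EtO)3SiH and Cp*Ru(MeCN)3PF6 would give the alkenylsilane F11 (either regioisomer serves). Bu4NF, buffered with AcOH, then effects protodesilylation to the (E)-alkene and removes both silyl ethers, returning to the route at 27.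

## Further compounds

F1 | step 11 | benzoate-free endo adduct of 10 and 11 (H on C12) | O=C1O[C@@H](O[C@@H]3C[C@H](C)CC[C@H]3C(C)C)[C@H]2[C@@H]1[C@@H](O[Si](C(C)C)(C(C)C)C(C)C)C=C3C[C@H](O[Si](c4ccccc4)(c4ccccc4)C(C)(C)C)C[C@@H]23
F2 | step 11 | α-hydroxy lactone (free O11 hydroxyl on C12) | O=C1O[C@@H](O[C@@H]3C[C@H](C)CC[C@H]3C(C)C)[C@H]2[C@]1(O)[C@@H](O[Si](C(C)C)(C(C)C)C(C)C)C=C3C[C@H](O[Si](c4ccccc4)(c4ccccc4)C(C)(C)C)C[C@@H]23
F3 | step 12 | dithiane acid (1,3-dithian-2-yl as C23 on C22, free C13 acid, O11 benzoate) | S1CCCSC1[C@H]2[C@@](OC(=O)c3ccccc3)(C(=O)O)[C@@H](O[Si](C(C)C)(C(C)C)C(C)C)C=C3C[C@H](O[Si](c4ccccc4)(c4ccccc4)C(C)(C)C)C[C@@H]23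
F4 | step 13 | (E)-enoate acid (O11 benzoate) | CCOC(=O)/C(C)=C/[C@H]1[C@@](OC(=O)c2ccccc2)(C(=O)O)[C@@H](O[Si](C(C)C)(C(C)C)C(C)C)C=C2C[C@H](O[Si](c3ccccc3)(c3ccccc3)C(C)(C)C)C[C@@H]12
F5 | step 13 | (E)-hydroxy ester acid (free O11 hydroxyl) | CCOC(=O)/C(C)=C/[C@H]1[C@@](O)(C(=O)O)[C@@H](O[Si](C(C)C)(C(C)C)C(C)C)C=C2C[C@H](O[Si](c3ccccc3)(c3ccccc3)C(C)(C)C)C[C@@H]12
F0 | step 14 | none | none
F6 | step 16 | bis(lactol acetate) at C10 and C13 | CC(=O)OC1O[C@@]23C(OC(C)=O)O[C@]4(C[C@H](O[Si](c5ccccc5)(c5ccccc5)C(C)(C)C)C[C@H]4[C@H]2C=C1C)C[C@@H]3O[Si](C(C)C)(C(C)C)C(C)C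
F7 | step 16 | C10-alkenylated cage lactol acetate | CCCCCCC/C=C/[C@H]1O[C@@]23C(OC(C)=O)O[C@]4(C[C@H](O[Si](c5ccccc5)(c5ccccc5)C(C)(C)C)C[C@H]4[C@H]2C=C1C)C[C@@H]3O[Si](C(C)C)(C(C)C)C(C)C
F8 | step 16 | C10-alkenylated cage lactol | CCCCCCC/C=C/[C@H]1O[C@@]23C(O)O[C@]4(C[C@H](O[Si](c5ccccc5)(c5ccccc5)C(C)(C)C)C[C@H]4[C@H]2C=C1C)C[C@@H]3O[Si](C(C)C)(C(C)C)C(C)C
F9 | step 18 | potassium trifluoro(non-1-yn-1-yl)borate | CCCCCCCC#C[B-](F)(F)F.[K+]
F10 | step 18 | C10 non-1-ynyl analogue of 26 | CCCCCCCC#C[C@H]1O[C@@]23C(=O)O[C@]4(C[C@H](O[Si](c5ccccc5)(c5ccccc5)C(C)(C)C)C[C@H]4[C@H]2C=C1C)C[C@@H]3O[Si](C(C)C)(C(C)C)C(C)C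
F11 | step 18 | C9-triethoxysilyl alkenylsilane from trans-hydrosilylation of F10 | CCCCCCC/C=C(\[Si](OCC)(OCC)OCC)[C@H]1O[C@@]23C(=O)O[C@]4(C[C@H](O[Si](c5ccccc5)(c5ccccc5)C(C)(C)C)C[C@H]4[C@H]2C=C1C)C[C@@H]3O[Si](C(C)C)(C(C)C)C(C)C
A1 | alternative 1 | Pauson–Khand product: cage lactone fused to a cyclopentenone (C18 ketone, C20=C21), O28 silyl ether | CCCCCCC/C=C/[C@H]1O[C@@]23C(=O)O[C@]4(CC(=O)C=C4[C@H]2C=C1C)C[C@H]3O[Si](C)(C)C(C)(C)C
A2 | alternative 2 | cascade product: tricyclic cage lactone with free O11 hydroxyl, 4-methoxybenzyloxymethyl on C22, silyl ethers on O19 and O28 | O[C@@]23C(=O)O[C@]4(C[C@H](O[Si](C)(C)C(C)(C)C)C[C@H]4[C@H]2COCc1ccc(OC)cc1)C[C@H]3O[Si](C)(C)C(C)(C)C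
A3 | alternative 3 | Ireland–Claisen product: dihydropyran-2-carboxylic acid with quaternary C12 and a methylenecyclopentyl group on C22 | CCCCCCC/C=C/[C@H]1O[C@](C(=O)O)(COCc3ccc(OC)cc3)[C@H](C=C1C)[C@@H]2C[C@@H](O[Si](C)(C)C(C)(C)C)CC2=C
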